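The runs were computed for substances that don't exist; noise was put on by code.

Carrying a straight batch line's pace into a flask can mislead when that flask's stock of starting material lies below anything the line was drawn through, and I nearly fell into it here.

| flask | starting material | precatalyst | remark | time |
|---|---|---|---|---|
| west | 0.010 M | 1 mol% | run made earlier |  |
| north-east | 0.010 M | 0.5 mol% | run made earlier |  |
| south-west | 0.010 M | 0.75 mol% | run made earlier |  |
| epsilon | 0.010 M | 1 mol% | one stirred flow tank at steady state, fed with the mixture as stated, mean residence time 1.0 h |  |
| theta | 0.010 M (fed, over 0.800 h) | 1 mol% | a stirred flask in which starting material is dosed at a steady rate over 0.800 h without added volume, worked up at 1.0 h | 1.0 h |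
| delta | 0.010 M | 1 mol% | everything together in a closed stirred flask, run for 1.0 h | 1.0 h |
| alpha | 0.010 M | 1 mol% | one stirred flow tank at steady state, fed with the mixture as stated, mean residence time 3.00 h |  |

| run | time / min | target / % | starting material / % |
|---|---|---|---|
| west | 3.00 | 0.3 | 99.7 |
| west | 10.0 | 4.9 | 94.5 |
| west | 15.0 | 10.3 | 89.3 |
| west | 25.0 | 18.2 | 81.0 |
| west | 40.0 | 30.7 | 68.5 |
| west | 50.0 | 41.4 | 58.7 |
| west | 60.0 | 49.2 | 51.4 |
| north-east | 3.00 | 0.6 | 100.9 |
| north-east | 4.00 | 0.2 | 99.3 |
| north-east | 6.00 | 1.4 | 98.8 |
| north-east | 10.0 | 1.9 | 97.0 |
| north-east | 15.0 | 5.1 | 95.1 |
| north-east | 25.0 | 9.6 | 90.9 |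
| north-east | 40.0 | 15.7 | 83.2 |
| south-west | 5.00 | 1.5 | 98.5 |
| south-west | 10.0 | 3.7 | 95.8 |
| south-west | 15.0 | 7.6 | 92.0 |
| south-west | 20.0 | 10.1 | 88.3 |
| south-west | 25.0 | 13.1 | 84.7 |
| south-west | 30.0 | 17.1 | 82.6 |
| south-west | 40.0 | 24.5 | 75.9 |

(scatter of a reading: 0.5 percentage points)

- the stated concentrations are those of everything mixed, before any reaction; amounts are the same in each set-up
- steps under discussion: starting material + free catalyst <-> catalyst intermediate A; catalyst intermediate A -> catalyst intermediate B; catalyst intermediate B -> free catalyst + target; free catalyst -> spent catalyst; precatalyst -> free catalyst
- the feed brings no volume worth counting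
- the earlier runs were made in a closed, stirred flask

- the set-up with the highest amount of target at the outlet or at the end, in percent of the starting material put in ("none" if the first two lie within 2 percentage points) (epsilon / theta / delta / alpha / none)
- amount of target at the outlet or at the end, in percent of the starting material put in, epsilon
- amount of target at the outlet or at the end, in percent of the starting material put in, theta
- amount of target at the outlet or at the end, in percent of the starting material put in, delta
- amount of target at the outlet or at the end, in percent of the starting material put in, alpha

My bench rule was that target grows at a steady pace, apparently zero order in starting material, because the west line stayed straight to its last reading. From that run I read a clearing time, the time this loading would need to turn one whole charge at that pace, of 113 min, after a wait of 4.47 min. For delta, a repeat of west, the rule gave 49.2%. But west was last seen at 51.4% starting material, a c(starting material) of 0.00514 M, and no earlier run shows the pace below this floor, since the other two ended with more starting material than west. In alpha the residence time is 1.59 clearing times, so the rule asks for more than the charge, and it stops there.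

In theta the clearing time is 2.35 dosing times, so stock builds up, but slowly: the rule put its crossing of the floor at 39.6 min. This is the floor time, the time a dosed flask spends below the floor until dosing minus consumption lifts its stock over it. That was too much of 1.0 h to ignore, so I went round again, taking 0.5 of the pace below the floor, as if pace followed a stock averaging that fraction of the floor. On that assumption of mine the floor time became 30.1 min and my estimate of theta's target 37.8%.

The forecast chose alpha, with 48.5% (43% to 52%) for epsilon, 48% (44% to 51%) for theta, 49.5% (48% to 51%) for delta and 88% (68% to 97%) for alpha, holding that dosing “outpaces turnover, so the catalyst stays saturated”. My theta figure lay below that range.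

The flasks gave 44.8% for epsilon, 39.9% for theta, 48.4% for delta and 82.7% for alpha, so alpha led.

    starting material + free catalyst ⇌ catalyst intermediate A (K = 140 M⁻¹, k = 250 M⁻¹ s⁻¹)
    catalyst intermediate A → catalyst intermediate B (k = 0.0580 s⁻¹)
    catalyst intermediate B → free catalyst + target (k = 0.0300 s⁻¹)
    free catalyst → spent catalyst (k = 1.20 × 10⁻⁶ s⁻¹)
    precatalyst → free catalyst (k = 0.00350 s⁻¹)

At 0.500 h, inside its floor time, theta held 47.1% starting material, under the floor, with 14.8% target against 23.0% in delta at that moment, a gap of 8.2 percentage points against 8.5 points at the end. The flask dosed like theta but with 0.040 M of starting material at the same loading has the floor at 12.8% of its charge and, by the rule, a floor time of 7.42 min, and it gave 54.0%.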